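The whole plan depends on cutting the C6a–C11a bond, the single bond that joins the two stereocentres. C11a lies between O11 and electron-rich ring A, so as a CH2 group it offers a hydridic C–H bond. C6a carries ring D and C6, so it can serve as a donor/acceptor carbene carbon with C6 as its ester. One chiral dirhodium-catalysed 1,5 C–H insertion then closes dihydrofuran ring C and sets both centres cis. The precursor is a ring D aryldiazoacetate whose O11 bears the O5-silylated ring A/E chromenylmethyl group. C10 already holds the prenyl group, and O8 and O9 carry two different acetal groups, cleaved later by hydride and by fluoride.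

Key step: step 15

Assumption: the S-configured phthaloyl-tert-leucinate catalyst is taken to give the 2R,3S ester, by analogy with simpler 2-(benzyloxy)phenyl diazoacetates. If the sense of induction is opposite on this substrate, the R-configured catalyst is used.

Locants and abbreviations:
- Locants follow pterocarpan numbering. Ring E is the pyran on ring A and ring F is the pyran on ring D.
- TBS = tert-butyldimethylsilyl.
- POM = pivaloyloxymethyl, CH2OC(O)t-Bu.
- SEM = 2-(trimethylsilyl)ethoxymethyl.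
- prenyl = 3-methylbut-2-en-1-yl.

**Fragment A (rings A and E)**

Step 1
Reactants: 1 resorcinol; 2 3-methylbut-2-enal
Product: 4 2,2-dimethyl-2H-chromen-7-ol, via ortho-quinone methide 3 (not isolated)
Conditions: ethylenediammonium diacetate (10 mol %), excess 1, xylene, 140 °C
Reagents that add atoms: none
Why: Amine-salt-catalysed Knoevenagel-type condensation at C4 of resorcinol, the least hindered activated position, gives 3, and its oxa-6π electrocyclisation closes ring E (formal [3+3] chromene annulation).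

Step 2
Reactants: 4 2,2-dimethyl-2H-chromen-7-ol
Product: 5 7-hydroxy-2,2-dimethyl-2H-chromene-6-carbaldehyde
Conditions: MgCl2, Et3N, (CH2O)n, MeCN, 80 °C; aq. HCl work-up
Reagents that add atoms: paraformaldehyde (as formaldehyde), C=O
Why: The magnesium-templated Casnati–Skattebøl formylation reacts only ortho to the hydroxyl, and C6 should be preferred over C8, which sits between two oxygens, as is usual for 3-alkoxyphenols.

Step 3
Reactants: 5 7-hydroxy-2,2-dimethyl-2H-chromene-6-carbaldehyde
Product: 6 7-(TBS-oxy)-2,2-dimethyl-2H-chromene-6-carbaldehyde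
Conditions: TBSCl, imidazole, DMF, rt
Reagents that add atoms: tert-butyldimethylsilyl chloride, CC(C)(C)[Si](C)(C)Cl
Why: Imidazole-promoted silylation masks the future O5 as a fluoride-labile ether that tolerates hydride, zerovalent palladium and the carbene.

Step 4
Reactants: 6 7-(TBS-oxy)-2,2-dimethyl-2H-chromene-6-carbaldehyde
Product: 7 [7-(TBS-oxy)-2,2-dimethyl-2H-chromen-6-yl]methanol (fragment A)
Conditions: NaBH4, THF/MeOH, 0 °C; aq. NH4Cl
Reagents that add atoms: none
Why: Borohydride reduction of the aldehyde is fast at 0 °C, and a prompt mild quench should keep the silyl group from moving to the new benzylic oxygen.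

**Ring D and assembly**

Step 5
Reactants: 8 3,4-dihydroxybenzaldehyde
Product: 9 (4-formyl-2-hydroxyphenoxy)methyl pivalate
Conditions: chloromethyl pivalate (1 equiv), NaHCO3, NaI (cat.), DMF, 40 °C
Reagents that add atoms: chloromethyl pivalate, CC(C)(C)C(=O)OCCl
Why: Williamson-type alkylation under bicarbonate reaches only the 4-hydroxyl, which the para formyl group makes the more acidic, so the future O8 carries from the start a group that hydride will later remove.

Step 6
Reactants: 9 (4-formyl-2-hydroxyphenoxy)methyl pivalate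
Product: 10 [4-formyl-2-(SEM-oxy)phenoxy]methyl pivalate
Conditions: SEMCl, i-Pr2NEt, CH2Cl2, 0 °C to rt
Reagents that add atoms: 2-(trimethylsilyl)ethoxymethyl chloride, C[Si](C)(C)CCOCCl
Why: Acetal-type O-alkylation of the remaining phenol (future O9) installs an alkyl-type group that cannot migrate to a neighbouring phenol, is orthogonal to POM, and leaves without acid.

Step 7
Reactants: 10 [4-formyl-2-(SEM-oxy)phenoxy]methyl pivalate
Product: 12 [4-hydroxy-2-(SEM-oxy)phenoxy]methyl pivalate, via aryl formate 11 (not isolated)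
Conditions: mCPBA, CH2Cl2, 0 °C to rt; then Et3N (cat.), MeOH, 0 °C
Reagents that add atoms: 3-chloroperbenzoic acid, O=C(OO)c1cccc(Cl)c1
Why: In this Baeyer–Villiger oxidation the alkoxy donors favour aryl migration, and the very labile formate 11 is methanolysed under conditions that leave the hindered pivalate intact, which frees the future O11.

Step 8
Reactants: 12 [4-hydroxy-2-(SEM-oxy)phenoxy]methyl pivalate
Product: 13 [5-bromo-4-hydroxy-2-(SEM-oxy)phenoxy]methyl pivalate
Conditions: NBS, MeCN, −20 to 0 °C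
Reagents that add atoms: N-bromosuccinimide, O=C1CCC(=O)N1Br
Why: Electrophilic aromatic bromination goes ortho to the free hydroxyl and para to the O9 ether, at the future C6b, because the other ortho site lies between two oxygens, and the bromine then serves as both blocking group and coupling handle.

Step 9
Reactants: 14 2-methylbut-3-en-2-ol
Product: 15 tert-butyl 2-methylbut-3-en-2-yl carbonate
Conditions: n-BuLi, THF, −78 to 0 °C; then Boc2O
Reagents that add atoms: di-tert-butyl dicarbonate, CC(C)(C)OC(=O)OC(=O)OC(C)(C)C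
Why: O-acylation of the deprotonated tertiary alcohol with Boc2O is the routine way to a tertiary allylic mixed carbonate.

Step 10
Reactants: 13 [5-bromo-4-hydroxy-2-(SEM-oxy)phenoxy]methyl pivalate; 15 tert-butyl 2-methylbut-3-en-2-yl carbonate
Product: 16 {5-bromo-4-[(2-methylbut-3-en-2-yl)oxy]-2-(SEM-oxy)phenoxy}methyl pivalate
Conditions: Pd(PPh3)4 (cat.), THF, 0 °C
Reagents that add atoms: none
Why: Tsuji–Trost O-allylation under kinetic control at low temperature places the phenol oxygen on the more substituted allyl terminus, and oxidative addition into the electron-rich C–Br bond should not compete at 0 °C.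

Step 11
Reactants: 16 {5-bromo-4-[(2-methylbut-3-en-2-yl)oxy]-2-(SEM-oxy)phenoxy}methyl pivalate
Product: 18 [5-bromo-4-hydroxy-3-prenyl-2-(SEM-oxy)phenoxy]methyl pivalate, via ortho-dienone 17 (not isolated)
Conditions: DMF, 120 °C, argon
Reagents that add atoms: none
Why: In this aromatic Claisen rearrangement C6b is blocked by bromine, so the [3,3] shift can end productively only at C10; the shift turns the 1,1-dimethylallyl unit into the linear prenyl group, and tautomerisation of 17 restores the O11 phenol.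

Step 12
Reactants: 18 [5-bromo-4-hydroxy-3-prenyl-2-(SEM-oxy)phenoxy]methyl pivalate; 7 [7-(TBS-oxy)-2,2-dimethyl-2H-chromen-6-yl]methanol
Product: 19 {5-bromo-4-{[7-(TBS-oxy)-2,2-dimethyl-2H-chromen-6-yl]methoxy}-3-prenyl-2-(SEM-oxy)phenoxy}methyl pivalate
Conditions: PPh3, DIAD, THF, 0 °C to rt
Reagents that add atoms: none
Why: Mitsunobu etherification joins the acidic ortho-bromophenol to the primary benzylic alcohol under near-neutral conditions that spare the silyl, acetal and ester groups.

Step 13
Reactants: 19 aryl bromide from step 12; 20 methyl bromoacetate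
Product: 22 methyl 2-{2-{[7-(TBS-oxy)-2,2-dimethyl-2H-chromen-6-yl]methoxy}-3-prenyl-5-(POM-oxy)-4-(SEM-oxy)phenyl}acetate, via Reformatsky reagent 21 (not isolated)
Conditions: 20, Zn dust (TMSCl-activated), THF, 40 °C; then 19, Pd2(dba)3 (cat.), XPhos (cat.), THF, 60 °C
Reagents that add atoms: none
Why: In this Negishi-type α-arylation the weakly basic Reformatsky reagent couples with the aryl bromide on a bulky biarylphosphine palladium catalyst, tolerates pivalate, silyl ether and alkenes, and transmetalates fast enough to outrun direct arylation of ring A.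

Step 14
Reactants: 22 methyl arylacetate from step 13
Product: 23 methyl 2-diazo-2-{2-{[7-(TBS-oxy)-2,2-dimethyl-2H-chromen-6-yl]methoxy}-3-prenyl-5-(POM-oxy)-4-(SEM-oxy)phenyl}acetate
Conditions: 4-acetamidobenzenesulfonyl azide, DBU, dry MeCN, 0 °C to rt
Reagents that add atoms: 4-acetamidobenzenesulfonyl azide, CC(=O)Nc1ccc(cc1)S(=O)(=O)N=[N+]=[N-]
Why: Regitz diazo transfer from the sulfonyl azide to the DBU-activated benzylic methylene is the standard entry to aryldiazoacetates, and dry conditions keep the aryl silyl ether in place.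

Step 15
Reactants: 23 methyl aryldiazoacetate from step 14
Product: 25 methyl (2R,3S)-2-[7-(TBS-oxy)-2,2-dimethyl-2H-chromen-6-yl]-7-prenyl-5-(POM-oxy)-6-(SEM-oxy)-2,3-dihydrobenzofuran-3-carboxylate (cis), via rhodium carbene 24 (not isolated)
Conditions: Rh2(S-PTTL)4, dirhodium tetrakis[N-phthaloyl-(S)-tert-leucinate] (1–2 mol %), toluene (0.01 M), 4 Å MS, −60 °C
Reagents that add atoms: none
Why: The catalyst expels N2 from 23 to give the donor/acceptor carbene 24, which takes up one O11–CH2 hydrogen in a concerted, asynchronous, hydride-transfer-like three-centre transition state while the C6a–C11a bond forms. The closest known reaction type is the dirhodium-carboxylate-catalysed 1,5 C–H insertion of 2-(benzyloxy)phenyl diazoacetates, which leads to cis-2-aryl-2,3-dihydrobenzofuran-3-carboxylates. Ring C closes through a five-membered insertion transition state made of the carbene carbon, C6b, C10a, O11 and C11a. C6a and C11a are both set by the chiral pocket of the four phthalimido-tert-leucinate ligands, which selects one carbene face and one enantiotopic benzylic hydrogen, and the cis relation is the kinetic outcome of that transition state. The step needs site selectivity and chemoselectivity over the ring E and prenyl alkenes and the acetal CH2 groups, and the substrate secures both: only the O11–CH2 bond lies within five-membered reach, O11 and the O3/O5-donor ring A activate it, the C10 prenyl group pushes the benzyl ether towards the carbene, and the alkenes could be reached only through medium or meta-bridged rings. High dilution and low temperature suppress intermolecular cyclopropanation and carbene dimerisation, and no base is present that could epimerise C6a.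

Step 16
Reactants: 25 cis ester from step 15
Product: 27 (2R,3R)-2-[7-(TBS-oxy)-2,2-dimethyl-2H-chromen-6-yl]-3-(hydroxymethyl)-7-prenyl-6-(SEM-oxy)-2,3-dihydrobenzofuran-5-ol, via aryloxymethanol 26 (not isolated)
Conditions: LiAlH4, THF, −40 to 0 °C; aq. potassium sodium tartrate work-up
Reagents that add atoms: none
Why: Hydride reduction at low temperature is faster than enolisation, so C6a keeps its configuration and O11 is not eliminated, and the same reagent reduces the pivalate so that hemiacetal 26 collapses and frees O8 without a separate step.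

Step 17
Reactants: 27 phenol alcohol from step 16; 28 3-chloro-3-methylbut-1-yne
Product: 29 {(2R,3R)-2-[7-(TBS-oxy)-2,2-dimethyl-2H-chromen-6-yl]-5-[(2-methylbut-3-yn-2-yl)oxy]-7-prenyl-6-(SEM-oxy)-2,3-dihydrobenzofuran-3-yl}methanol
Conditions: DBU, CuCl2 (1 mol %), dry MeCN, 0 °C
Reagents that add atoms: none
Why: Copper-catalysed propargylic etherification alkylates the only free phenol, O8, in preference to the aliphatic alcohol, and the SEM group on O9 cannot migrate under base.

Step 18
Reactants: 29 propargyl ether from step 17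
Product: 30 6-{(2R,3R)-3-(hydroxymethyl)-5-[(2-methylbut-3-yn-2-yl)oxy]-7-prenyl-6-(SEM-oxy)-2,3-dihydrobenzofuran-2-yl}-2,2-dimethyl-2H-chromen-7-ol
Conditions: TBAF/AcOH (equimolar), THF, 0 °C
Reagents that add atoms: none
Why: Acetic-acid-buffered fluoride cleaves the aryl silyl ether quickly while keeping O5 protonated, which guards ring C against opening at the benzylic C11a–O11 bond, and it leaves the SEM ether intact at 0 °C.

Step 19
Reactants: 30 phenol alcohol from step 18
Product: 31 (6aR,11aR)-8-[(2-methylbut-3-yn-2-yl)oxy]-10-prenyl-9-(SEM-oxy)pterocarpan bearing the 2,2-dimethylpyran ring E at C2–C3 (oxygen on C3)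
Conditions: PPh3, DIAD, THF (0.01 M), 0 °C to rt
Reagents that add atoms: none
Why: In this intramolecular Mitsunobu etherification O5 displaces the activated primary C6 oxygen in a 6-exo-tet closure of ring B that touches neither stereocentre, and the cis arrangement from step 15 holds C6 within reach of O5.

Step 20
Reactants: 31 pterocarpan propargyl ether from step 19
Product: 34 9-O-SEM-lespecyrtin E4 (6aR,11aR), via allenylphenol 32 (not isolated), via ortho-quinone methide 33 (not isolated)
Conditions: o-xylene, 140 °C, argon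
Reagents that add atoms: none
Why: In this aromatic propargyl Claisen cascade a [3,3] shift to C7, the only free ortho position of O8, followed by rearomatisation gives 32, and a 1,5-hydrogen shift to 33 followed by oxa-6π electrocyclisation closes ring F under neutral thermal conditions.

Step 21
Reactants: 34 9-O-SEM-lespecyrtin E4
Product: 35 lespecyrtin E4 (6aR,11aR)
Conditions: TBAF, DMPU/THF, 4 Å MS, 60 °C; aq. NH4Cl
Reagents that add atoms: none
Why: Fluoride attacks the remote trimethylsilyl group and the SEM acetal fragments, so the hindered O9 phenol is freed without acid, which spares the ortho prenyl group, both chromenes and the C11a–O11 bond now locked in the cis-fused tetracycle.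

**Compound list**

1 | resorcinol | Oc1cccc(O)c1 | starting material
2 | 3-methylbut-2-enal | CC(C)=CC=O | starting material
3 | 3-hydroxy-6-(3-methylbut-2-en-1-ylidene)cyclohexa-2,4-dien-1-one, formed in the flask | CC(C)=CC=C1C=CC(O)=CC1=O | intermediate
4 | 2,2-dimethyl-2H-chromen-7-ol | CC1(C)C=Cc2ccc(O)cc2O1 | intermediate
5 | 7-hydroxy-2,2-dimethyl-2H-chromene-6-carbaldehyde | CC1(C)C=Cc2cc(C=O)c(O)cc2O1 | intermediate
6 | 7-(TBS-oxy)-2,2-dimethyl-2H-chromene-6-carbaldehyde | CC1(C)C=Cc2cc(C=O)c(O[Si](C)(C)C(C)(C)C)cc2O1 | intermediate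
7 | [7-(TBS-oxy)-2,2-dimethyl-2H-chromen-6-yl]methanol | CC1(C)C=Cc2cc(CO)c(O[Si](C)(C)C(C)(C)C)cc2O1 | intermediate
8 | 3,4-dihydroxybenzaldehyde | O=Cc1ccc(O)c(O)c1 | starting material
9 | (4-formyl-2-hydroxyphenoxy)methyl pivalate | O=Cc1ccc(OCOC(=O)C(C)(C)C)c(O)c1 | intermediate
10 | [4-formyl-2-(SEM-oxy)phenoxy]methyl pivalate | O=Cc1ccc(OCOC(=O)C(C)(C)C)c(OCOCC[Si](C)(C)C)c1 | intermediate
11 | [4-(formyloxy)-2-(SEM-oxy)phenoxy]methyl pivalate, formed in the flask | O=COc1ccc(OCOC(=O)C(C)(C)C)c(OCOCC[Si](C)(C)C)c1 | intermediate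
12 | [4-hydroxy-2-(SEM-oxy)phenoxy]methyl pivalate | Oc1ccc(OCOC(=O)C(C)(C)C)c(OCOCC[Si](C)(C)C)c1 | intermediate
13 | [5-bromo-4-hydroxy-2-(SEM-oxy)phenoxy]methyl pivalate | Oc1cc(OCOCC[Si](C)(C)C)c(OCOC(=O)C(C)(C)C)cc1Br | intermediate
14 | 2-methylbut-3-en-2-ol | C=CC(C)(C)O | starting material
15 | tert-butyl 2-methylbut-3-en-2-yl carbonate | C=CC(C)(C)OC(=O)OC(C)(C)C | intermediate
16 | {5-bromo-4-[(2-methylbut-3-en-2-yl)oxy]-2-(SEM-oxy)phenoxy}methyl pivalate | C=CC(C)(C)Oc1cc(OCOCC[Si](C)(C)C)c(OCOC(=O)C(C)(C)C)cc1Br | intermediate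
17 | 6-prenylcyclohexa-2,4-dienone from the [3,3] shift, formed in the flask | CC(C)=CCC1C(=O)C(Br)=CC(OCOC(=O)C(C)(C)C)=C1OCOCC[Si](C)(C)C | intermediate
18 | [5-bromo-4-hydroxy-3-prenyl-2-(SEM-oxy)phenoxy]methyl pivalate | CC(C)=CCc1c(O)c(Br)cc(OCOC(=O)C(C)(C)C)c1OCOCC[Si](C)(C)C | intermediate
19 | {5-bromo-4-{[7-(TBS-oxy)-2,2-dimethyl-2H-chromen-6-yl]methoxy}-3-prenyl-2-(SEM-oxy)phenoxy}methyl pivalate | CC(C)=CCc1c(OCc2cc3C=CC(C)(C)Oc3cc2O[Si](C)(C)C(C)(C)C)c(Br)cc(OCOC(=O)C(C)(C)C)c1OCOCC[Si](C)(C)C | intermediate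
20 | methyl bromoacetate | COC(=O)CBr | starting material
21 | (2-methoxy-2-oxoethyl)zinc bromide, formed in the flask | COC(=O)C[Zn]Br | intermediate
22 | methyl 2-{2-{[7-(TBS-oxy)-2,2-dimethyl-2H-chromen-6-yl]methoxy}-3-prenyl-5-(POM-oxy)-4-(SEM-oxy)phenyl}acetate | CC(C)=CCc1c(OCc2cc3C=CC(C)(C)Oc3cc2O[Si](C)(C)C(C)(C)C)c(CC(=O)OC)cc(OCOC(=O)C(C)(C)C)c1OCOCC[Si](C)(C)C | intermediate
23 | methyl 2-diazo-2-{2-{[7-(TBS-oxy)-2,2-dimethyl-2H-chromen-6-yl]methoxy}-3-prenyl-5-(POM-oxy)-4-(SEM-oxy)phenyl}acetate | COC(=O)C(=[N+]=[N-])c1cc(OCOC(=O)C(C)(C)C)c(OCOCC[Si](C)(C)C)c(CC=C(C)C)c1OCc1cc2C=CC(C)(C)Oc2cc1O[Si](C)(C)C(C)(C)C | intermediate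
24 | rhodium carbene of 23 (dirhodium core and ligands shown as one Rh), formed in the flask | COC(=O)C(=[Rh])c1cc(OCOC(=O)C(C)(C)C)c(OCOCC[Si](C)(C)C)c(CC=C(C)C)c1OCc1cc2C=CC(C)(C)Oc2cc1O[Si](C)(C)C(C)(C)C | intermediate
25 | methyl (2R,3S)-2-[7-(TBS-oxy)-2,2-dimethyl-2H-chromen-6-yl]-7-prenyl-5-(POM-oxy)-6-(SEM-oxy)-2,3-dihydrobenzofuran-3-carboxylate | COC(=O)[C@H]1c2cc(OCOC(=O)C(C)(C)C)c(OCOCC[Si](C)(C)C)c(CC=C(C)C)c2O[C@H]1c1cc2C=CC(C)(C)Oc2cc1O[Si](C)(C)C(C)(C)C | intermediate
26 | (2R,3R)-5-(hydroxymethoxy)-3-(hydroxymethyl) analogue of 27, formed in the flask | OC[C@H]1c2cc(OCO)c(OCOCC[Si](C)(C)C)c(CC=C(C)C)c2O[C@H]1c1cc2C=CC(C)(C)Oc2cc1O[Si](C)(C)C(C)(C)C | intermediate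
27 | (2R,3R)-2-[7-(TBS-oxy)-2,2-dimethyl-2H-chromen-6-yl]-3-(hydroxymethyl)-7-prenyl-6-(SEM-oxy)-2,3-dihydrobenzofuran-5-ol | OC[C@H]1c2cc(O)c(OCOCC[Si](C)(C)C)c(CC=C(C)C)c2O[C@H]1c1cc2C=CC(C)(C)Oc2cc1O[Si](C)(C)C(C)(C)C | intermediate
28 | 3-chloro-3-methylbut-1-yne | C#CC(C)(C)Cl | starting material
29 | {(2R,3R)-2-[7-(TBS-oxy)-2,2-dimethyl-2H-chromen-6-yl]-5-[(2-methylbut-3-yn-2-yl)oxy]-7-prenyl-6-(SEM-oxy)-2,3-dihydrobenzofuran-3-yl}methanol | OC[C@H]1c2cc(OC(C)(C)C#C)c(OCOCC[Si](C)(C)C)c(CC=C(C)C)c2O[C@H]1c1cc2C=CC(C)(C)Oc2cc1O[Si](C)(C)C(C)(C)C | intermediate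
30 | 6-{(2R,3R)-3-(hydroxymethyl)-5-[(2-methylbut-3-yn-2-yl)oxy]-7-prenyl-6-(SEM-oxy)-2,3-dihydrobenzofuran-2-yl}-2,2-dimethyl-2H-chromen-7-ol | OC[C@H]1c2cc(OC(C)(C)C#C)c(OCOCC[Si](C)(C)C)c(CC=C(C)C)c2O[C@H]1c1cc2C=CC(C)(C)Oc2cc1O | intermediate
31 | (6aR,11aR)-8-[(2-methylbut-3-yn-2-yl)oxy]-10-prenyl-9-(SEM-oxy)pterocarpan with ring E | CC(C)=CCc1c(OCOCC[Si](C)(C)C)c(OC(C)(C)C#C)cc2c1O[C@H]1c3cc4c(cc3OC[C@@H]21)OC(C)(C)C=C4 | intermediate
32 | (6aR,11aR)-8-hydroxy-7-(3-methylbuta-1,2-dien-1-yl) analogue of 31, formed in the flask | CC(C)=CCc1c(OCOCC[Si](C)(C)C)c(O)c(C=C=C(C)C)c2c1O[C@H]1c3cc4c(cc3OC[C@@H]21)OC(C)(C)C=C4 | intermediate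
33 | ring D ortho-quinone methide (C8 carbonyl, C7 3-methylbut-2-enylidene), formed in the flask | CC(C)=CCC1=C(OCOCC[Si](C)(C)C)C(=O)C(=CC=C(C)C)C2=C1O[C@H]1c3cc4c(cc3OC[C@@H]21)OC(C)(C)C=C4 | intermediate
34 | 9-O-SEM-lespecyrtin E4, (6aR,11aR) | CC(C)=CCc1c(OCOCC[Si](C)(C)C)c2c(c3c1O[C@H]1c4cc5c(cc4OC[C@@H]31)OC(C)(C)C=C5)C=CC(C)(C)O2 | intermediate
35 | lespecyrtin E4, (6aR,11aR) | CC(C)=CCc1c(O)c2c(c3c1O[C@H]1c4cc5c(cc4OC[C@@H]31)OC(C)(C)C=C5)C=CC(C)(C)O2 | target

**Step count**

- Total step count: 21.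
- Longest linear sequence: 16 steps (steps 5–8 and 10–21, from 3,4-dihydroxybenzaldehyde).

**Steps most likely to fail**

1. Step 15. The ortho silyloxy group on ring A and the flanking C10 prenyl group may fit the catalyst pocket poorly, so discrimination between the two carbene faces and the two benzylic hydrogens could erode. The fallback replaces catalyst control by resolution through covalent diastereomers.
   - It sets out from 29 carried forward in scalemic form. The primary alcohol is esterified with (S)-2-methoxy-2-phenylacetic acid (EDC, DMAP, CH2Cl2) to the (S)-O-methylmandelate ester F1.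
   - The wanted diastereomer is separated by chromatography or crystallisation and cleaved with LiAlH4 (THF, 0 °C).
   - The route is rejoined at 29 as a single enantiomer.

2. Step 13. Oxidative addition into the electron-rich, ortho-alkoxy C–Br bond may be slow, so protodebromination or palladium-mediated C–H arylation of ring A could take over. The fallback avoids palladium and diazo transfer altogether and bypasses steps 13 and 14.
   - It sets out from 19. Bromine–lithium exchange (n-BuLi, THF, −95 °C) and acylation with dimethyl oxalate should give the methyl arylglyoxylate F2.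
   - Condensation with tosylhydrazide (toluene, 60 °C) gives the tosylhydrazone F3.
   - Mild base (Et3N, CH2Cl2, rt) triggers Bamford–Stevens loss of sulfinate, and the route is rejoined at 23.

3. Step 18. Once O5 is unmasked, ring C may open reversibly at the doubly activated C11a–O11 bond through a quinone-methide pathway. That would scramble C11a before ring B locks it. The fallback activates C6 first, so that O5 is consumed the moment it is freed.
   - It sets out from 29. Mesylation (MsCl, Et3N, CH2Cl2, −20 °C) gives the primary mesylate F4.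
   - CsF (DMF, 0 °C to rt) removes the silyl group and the oxygen closes ring B at once by intramolecular SN2 displacement.
   - The route is rejoined at 31.

Further compounds
F1 | step 15 | (S)-2-methoxy-2-phenylacetate ester of 29 | CO[C@H](C(=O)OC[C@H]1c2cc(OC(C)(C)C#C)c(OCOCC[Si](C)(C)C)c(CC=C(C)C)c2O[C@H]1c1cc2C=CC(C)(C)Oc2cc1O[Si](C)(C)C(C)(C)C)c1ccccc1
F2 | step 13 | methyl 2-oxo-2-{2-{[7-(TBS-oxy)-2,2-dimethyl-2H-chromen-6-yl]methoxy}-3-prenyl-5-(POM-oxy)-4-(SEM-oxy)phenyl}acetate | COC(=O)C(=O)c1cc(OCOC(=O)C(C)(C)C)c(OCOCC[Si](C)(C)C)c(CC=C(C)C)c1OCc1cc2C=CC(C)(C)Oc2cc1O[Si](C)(C)C(C)(C)C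
F3 | step 13 | tosylhydrazone of F2 | COC(=O)C(=NNS(=O)(=O)c1ccc(C)cc1)c1cc(OCOC(=O)C(C)(C)C)c(OCOCC[Si](C)(C)C)c(CC=C(C)C)c1OCc1cc2C=CC(C)(C)Oc2cc1O[Si](C)(C)C(C)(C)C
F4 | step 18 | methanesulfonate of 29 | CS(=O)(=O)OC[C@H]1c2cc(OC(C)(C)C#C)c(OCOCC[Si](C)(C)C)c(CC=C(C)C)c2O[C@H]1c1cc2C=CC(C)(C)Oc2cc1O[Si](C)(C)C(C)(C)C
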